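## Retrosynthetic overview

1. Target acid 26 ⇐ methyl ester 24 ⇐ Csp3–Csp2 Negishi coupling (C9–C10) of dioxane iodide 13 with dienyl iodide 22, itself built from benzyl bromide and two propyne units by two hydrozirconation–iodination cycles.
2. Iodide 13 ⇐ ozonolysis, reduction and iodination of the spare enoate arm of 1,2-dioxane 10.
3. Dioxane 10 (the only ring, closed once) ⇐ C3–O bond: group-selective peroxy-Michael cyclisation of hydroperoxide 9. Its peroxy-bearing carbon carries two identical (S)-enoate arms and is not stereogenic until the ring closes, so this step sets C3 and C6 together.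
4. Hydroperoxide 9 ⇐ Co-catalysed hydroperoxysilylation (C6–O bond) of the C2-symmetric diester 7 ⇐ two-directional Evans alkylation of 3-bromo-2-(bromomethyl)prop-1-ene (sets C4 and C8), reduction, oxidation/Wittig.

Assumption: ring atoms are numbered O1, O2, C3 (bears the acetate arm), C4, C5, C6 and the side chain runs C7 to C14 throughout; the squaramide pseudo-enantiomer in step 5 is taken to be the matched one, which delivers 10.

## Route

Step 1
Reactants: 1 (4R)-4-benzyl-3-propanoyl-1,3-oxazolidin-2-one; 2 3-bromo-2-(bromomethyl)prop-1-ene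
Product: 4 (4R,4'R)-3,3'-[(2S,6S)-2,6-dimethyl-4-methylideneheptanedioyl]bis(4-benzyl-1,3-oxazolidin-2-one), via monoalkylated allylic bromide 3 (not isolated)
Conditions: NaN(SiMe3)2 (2.5 equiv), 1 (2.5 equiv), THF, −78 °C; then 2 (1.0 equiv), −78 → −30 °C
Reagents that add atoms: none
Why: Two-directional Evans asymmetric alkylation, in which the chelated (Z)-sodium enolate of the (R)-benzyl imide is attacked by the allylic bromide on the face opposite the benzyl group, twice, so both new methyl stereocentres (future C4 and C8) are (S).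

Step 2
Reactants: 4 bis-imide
Product: 5 (2S,6S)-2,6-dimethyl-4-methylideneheptane-1,7-diol
Conditions: LiBH4, MeOH (1 equiv per hydride), THF, 0 °C → rt
Reagents that add atoms: none
Why: Reductive cleavage of the N-acyl oxazolidinones by hydride attack at the exocyclic carbonyls gives the diol without touching the stereocentres or the alkene, and the auxiliary is recovered.

Step 3
Reactants: 5 diol
Product: 7 dimethyl (2E,4S,8S,9E)-4,8-dimethyl-6-methylideneundeca-2,9-dienedioate, via dialdehyde 6 (not isolated)
Conditions: TEMPO (20 mol %), PhI(OAc)2, CH2Cl2, rt; then Ph3P=CHCO2Me, rt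
Reagents that add atoms: methyl (triphenylphosphoranylidene)acetate, COC(=O)C=P(c1ccccc1)(c1ccccc1)c1ccccc1
Why: One-pot TEMPO/PhI(OAc)2 oxidation and Wittig olefination with a stabilised ylide traps the epimerisable α-methyl dialdehyde as it forms and gives both (E)-enoates.

Step 4
Reactants: 7 bis-enoate
Product: 8 dimethyl (2E,4S,8S,9E)-4,6,8-trimethyl-6-[(triethylsilyl)peroxy]undeca-2,9-dienedioate
Conditions: Co(thd)2 (10 mol %; thd = 2,2,6,6-tetramethylheptane-3,5-dionate), O2 (1 atm), Et3SiH, ClCH2CH2Cl, rt
Reagents that add atoms: dioxygen, O=O; triethylsilane, CC[SiH](CC)CC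
Why: Mukaiyama–Isayama hydroperoxysilylation, in which the cobalt hydride transfers H to the electron-rich 1,1-dialkyl alkene much faster than to the electron-poor enoates, and the tertiary radical is trapped by O2 and silylated; no stereocentre is created because C6 carries two identical arms.

Step 5
Reactants: 8 silyl peroxide
Product: 10 methyl (2E,4S)-5-[(3R,4S,6R)-3-(2-methoxy-2-oxoethyl)-4,6-dimethyl-1,2-dioxan-6-yl]-4-methylpent-2-enoate, via hydroperoxide 9 (not isolated)
Conditions: HCl (cat.), MeOH, 0 °C, evaporate; then quinidine- or quinine-derived 9-epi-squaramide 3-{[3,5-bis(trifluoromethyl)phenyl]amino}-4-[(6'-methoxycinchonan-9-yl)amino]cyclobut-3-ene-1,2-dione (10 mol %) as the single pseudo-enantiomer that gives 10, toluene, rt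
Reagents that add atoms: none
Why: Proposed new method: a catalyst-controlled, diastereotopic-group-selective intramolecular peroxy-Michael (hydroperoxide oxa-Michael) cyclisation in which the single C3–O bond formation creates both C3 and C6, because C6 of 9 is not stereogenic while its two (S)-enoate arms are identical; the quinuclidine nitrogen deprotonates the hydroperoxide, the squaramide N–H bonds activate one enoate carbonyl, and closure through the chair with the C4 methyl, the enoate and the non-reacting arm all equatorial (C6 methyl axial) gives the 3,4-trans (3R,4S,6R) isomer, the bulky ion-paired catalyst at the peroxide terminus raising the cost of the competing chair with the second arm axial, and since closure is reversible by retro-Michael the all-equatorial product is also the thermodynamic sink; the closest known reactions are the amine-promoted (Et2NH/CF3CH2OH) hydroperoxide oxa-Michael closure of 1,2-dioxanes and cinchona-amine or squaramide-catalysed asymmetric oxa-Michael and enone peroxidation reactions.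

Step 6
Reactants: 10 dioxane enoate
Product: 12 methyl 2-[(3R,4S,6R)-6-[(2S)-3-hydroxy-2-methylpropyl]-4,6-dimethyl-1,2-dioxan-3-yl]acetate, via aldehyde 11 (not isolated)
Conditions: O3, CH2Cl2/MeOH, −78 °C; then NaBH4, −78 → 0 °C
Reagents that add atoms: ozone, [O-][O+]=O
Why: Ozonolysis with reductive NaBH4 work-up cleaves the only C=C, and the α-methyl aldehyde is reduced in situ (no epimerisation at C8) while the dialkyl peroxide and saturated ester are inert.

Step 7
Reactants: 12 alcohol
Product: 13 methyl 2-[(3R,4S,6S)-6-[(2S)-3-iodo-2-methylpropyl]-4,6-dimethyl-1,2-dioxan-3-yl]acetate (C6 descriptor changes by CIP priority only)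
Conditions: PPh3 + I2 (premixed), imidazole, CH2Cl2, 0 °C
Reagents that add atoms: iodine, II
Why: Appel-type (Garegg–Samuelsson) iodination by SN2 displacement of the alkoxyphosphonium at the primary carbon; premixing PPh3 with I2 leaves no free phosphine to attack the peroxide.

Step 8
Reactants: 14 benzyl bromide; 15 prop-1-yn-1-ylmagnesium bromide
Product: 16 but-2-yn-1-ylbenzene
Conditions: CuBr (5 mol %), THF, 0 → 50 °C
Reagents that add atoms: none
Why: Copper-catalysed coupling of an alkynyl Grignard reagent with a benzylic bromide (SN2-type Csp–Csp3 coupling).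

Step 9
Reactants: 16 but-2-yn-1-ylbenzene
Product: 18 [(2E)-3-iodobut-2-en-1-yl]benzene, via alkenylzirconocene 17 (not isolated)
Conditions: Cp2Zr(H)Cl (2 equiv), THF, 50 °C; then I2, 0 °C
Reagents that add atoms: iodine, II
Why: Hydrozirconation–iodination, with syn Zr–H addition that equilibrates to zirconium on the less hindered methyl-bearing carbon and iodinolysis with retention, giving the (E)-iodide.

Step 10
Reactants: 18 vinyl iodide; 19 propyne
Product: 20 [(2E)-3-methylhex-2-en-4-yn-1-yl]benzene
Conditions: Pd(PPh3)2Cl2 (2 mol %), CuI (4 mol %), Et3N, THF, propyne (1 atm), rt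
Reagents that add atoms: none
Why: Sonogashira coupling proceeds with retention of the alkenyl iodide geometry.

Step 11
Reactants: 20 enyne
Product: 22 [(2E,4E)-5-iodo-3-methylhexa-2,4-dien-1-yl]benzene, via dienylzirconocene 21 (not isolated)
Conditions: Cp2Zr(H)Cl (2 equiv), THF, 50 °C; then I2, 0 °C
Reagents that add atoms: iodine, II
Why: Hydrozirconation–iodination of the alkyne (far more reactive than the trisubstituted alkene) places zirconium at the methyl terminus by syn addition, and iodinolysis with retention gives the (2E,4E)-dienyl iodide.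

Step 12
Reactants: 13 dioxane iodide; 22 dienyl iodide
Product: 24 methyl 2-[(3R,4S,6R)-4,6-dimethyl-6-[(2R,4E,6E)-2,4,6-trimethyl-8-phenylocta-4,6-dien-1-yl]-1,2-dioxan-3-yl]acetate, via alkylzinc iodide 23 (not isolated)
Conditions: Zn dust, LiCl, THF, 35 °C; then 22, Pd(dppf)Cl2 (5 mol %), THF, rt
Reagents that add atoms: none
Why: Negishi Csp3–Csp2 coupling, with ester-tolerant zinc insertion into the primary iodide and Pd-catalysed coupling in which oxidative addition occurs at the alkenyl iodide (so β-branching does not hinder it) with retention of diene geometry; C8 is untouched.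

Step 13
Reactants: 24 methyl ester
Product: 26 2-[(3R,4S,6R)-4,6-dimethyl-6-[(2R,4E,6E)-2,4,6-trimethyl-8-phenylocta-4,6-dien-1-yl]-1,2-dioxan-3-yl]acetic acid, via lithium carboxylate 25 (not isolated)
Conditions: LiOH, THF/H2O, 0 °C → rt; then 1 M HCl to pH 3
Reagents that add atoms: lithium hydroxide, [Li+].[OH-]
Why: Saponification of the unhindered methyl ester under mild, cold conditions that keep retro-Michael opening of the β-peroxy ester slow, followed by protonation.

## Compound list

1 | (4R)-4-benzyl-3-propanoyl-1,3-oxazolidin-2-one | CCC(=O)N1[C@H](Cc2ccccc2)COC1=O | starting material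
2 | 3-bromo-2-(bromomethyl)prop-1-ene | C=C(CBr)CBr | starting material
3 | (4R)-4-benzyl-3-[(2S)-4-(bromomethyl)-2-methylpent-4-enoyl]-1,3-oxazolidin-2-one | BrCC(=C)C[C@H](C)C(=O)N1[C@H](Cc2ccccc2)COC1=O | intermediate
4 | (4R,4'R)-3,3'-[(2S,6S)-2,6-dimethyl-4-methylideneheptanedioyl]bis(4-benzyl-1,3-oxazolidin-2-one) | O=C1OC[C@@H](Cc2ccccc2)N1C(=O)[C@@H](C)CC(=C)C[C@H](C)C(=O)N1[C@H](Cc2ccccc2)COC1=O | intermediate
5 | (2S,6S)-2,6-dimethyl-4-methylideneheptane-1,7-diol | OC[C@@H](C)CC(=C)C[C@H](C)CO | intermediate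
6 | (2S,6S)-2,6-dimethyl-4-methylideneheptanedial | O=C[C@@H](C)CC(=C)C[C@H](C)C=O | intermediate
7 | dimethyl (2E,4S,8S,9E)-4,8-dimethyl-6-methylideneundeca-2,9-dienedioate | COC(=O)/C=C/[C@@H](C)CC(=C)C[C@H](C)/C=C/C(=O)OC | intermediate
8 | dimethyl (2E,4S,8S,9E)-4,6,8-trimethyl-6-[(triethylsilyl)peroxy]undeca-2,9-dienedioate (C6 not stereogenic) | COC(=O)/C=C/[C@@H](C)CC(C)(OO[Si](CC)(CC)CC)C[C@H](C)/C=C/C(=O)OC | intermediate
9 | dimethyl (2E,4S,8S,9E)-6-hydroperoxy-4,6,8-trimethylundeca-2,9-dienedioate (C6 not stereogenic) | COC(=O)/C=C/[C@@H](C)CC(C)(OO)C[C@H](C)/C=C/C(=O)OC | intermediate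
10 | methyl (2E,4S)-5-[(3R,4S,6R)-3-(2-methoxy-2-oxoethyl)-4,6-dimethyl-1,2-dioxan-6-yl]-4-methylpent-2-enoate | COC(=O)/C=C/[C@@H](C)C[C@]1(C)C[C@H](C)[C@@H](CC(=O)OC)OO1 | intermediate
11 | methyl 2-[(3R,4S,6S)-4,6-dimethyl-6-[(2S)-2-methyl-3-oxopropyl]-1,2-dioxan-3-yl]acetate | O=C[C@@H](C)C[C@]1(C)C[C@H](C)[C@@H](CC(=O)OC)OO1 | intermediate
12 | methyl 2-[(3R,4S,6R)-6-[(2S)-3-hydroxy-2-methylpropyl]-4,6-dimethyl-1,2-dioxan-3-yl]acetate | OC[C@@H](C)C[C@]1(C)C[C@H](C)[C@@H](CC(=O)OC)OO1 | intermediate
13 | methyl 2-[(3R,4S,6S)-6-[(2S)-3-iodo-2-methylpropyl]-4,6-dimethyl-1,2-dioxan-3-yl]acetate | IC[C@@H](C)C[C@]1(C)C[C@H](C)[C@@H](CC(=O)OC)OO1 | intermediate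
14 | benzyl bromide | BrCc1ccccc1 | starting material
15 | prop-1-yn-1-ylmagnesium bromide | CC#C[Mg]Br | starting material
16 | but-2-yn-1-ylbenzene | CC#CCc1ccccc1 | intermediate
17 | chlorobis(cyclopentadienyl)[(2E)-4-phenylbut-2-en-2-yl]zirconium | C/C(=C\Cc1ccccc1)[Zr](Cl)(C1C=CC=C1)C1C=CC=C1 | intermediate
18 | [(2E)-3-iodobut-2-en-1-yl]benzene | C/C(I)=C\Cc1ccccc1 | intermediate
19 | propyne | CC#C | starting material
20 | [(2E)-3-methylhex-2-en-4-yn-1-yl]benzene | CC#C/C(C)=C/Cc1ccccc1 | intermediate
21 | chlorobis(cyclopentadienyl)[(2E,4E)-4-methyl-6-phenylhexa-2,4-dien-2-yl]zirconium | CC(=C\Cc1ccccc1)/C=C(\C)[Zr](Cl)(C1C=CC=C1)C1C=CC=C1 | intermediate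
22 | [(2E,4E)-5-iodo-3-methylhexa-2,4-dien-1-yl]benzene | CC(=C\Cc1ccccc1)/C=C(\C)I | intermediate
23 | iodo{(2S)-3-[(3R,4S,6S)-3-(2-methoxy-2-oxoethyl)-4,6-dimethyl-1,2-dioxan-6-yl]-2-methylpropyl}zinc | I[Zn]C[C@@H](C)C[C@]1(C)C[C@H](C)[C@@H](CC(=O)OC)OO1 | intermediate
24 | methyl 2-[(3R,4S,6R)-4,6-dimethyl-6-[(2R,4E,6E)-2,4,6-trimethyl-8-phenylocta-4,6-dien-1-yl]-1,2-dioxan-3-yl]acetate | CC(=C\Cc1ccccc1)/C=C(\C)C[C@@H](C)C[C@]1(C)C[C@H](C)[C@@H](CC(=O)OC)OO1 | intermediate
25 | lithium 2-[(3R,4S,6R)-4,6-dimethyl-6-[(2R,4E,6E)-2,4,6-trimethyl-8-phenylocta-4,6-dien-1-yl]-1,2-dioxan-3-yl]acetate | CC(=C\Cc1ccccc1)/C=C(\C)C[C@@H](C)C[C@]1(C)C[C@H](C)[C@@H](CC(=O)[O-])OO1.[Li+] | intermediate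
26 | 2-[(3R,4S,6R)-4,6-dimethyl-6-[(2R,4E,6E)-2,4,6-trimethyl-8-phenylocta-4,6-dien-1-yl]-1,2-dioxan-3-yl]acetic acid | CC(=C\Cc1ccccc1)/C=C(\C)C[C@@H](C)C[C@]1(C)C[C@H](C)[C@@H](CC(=O)O)OO1 | target

## Step count and risk

Total step count: 13 (steps 1–7, 12 and 13 on the main line; steps 8–11 for the side-chain iodide).
Longest linear sequence: 9 steps (1 → 7, 12, 13).

The three steps most likely to fail are 5, 12 and 4.

The cyclisation of step 5 is the proposed new reaction, and its risk is insufficient discrimination between the two arms (C6) or a slow catalytic turnover. The fallback uses the known amine-promoted hydroperoxide oxa-Michael closure and replaces catalyst control by separation and recycling. It sets out from hydroperoxide 9 (made as in the first stage of step 5) and treats it with Et2NH in CF3CH2OH at rt. This gives 10 together with its C6 epimer methyl (2E,4S)-5-[(3R,4S,6S)-3-(2-methoxy-2-oxoethyl)-4,6-dimethyl-1,2-dioxan-6-yl]-4-methylpent-2-enoate F3, which are separated on silica. Because C6 is not stereogenic in 9, F3 is not a dead end: re-exposure to the same basic medium is expected to reopen it by retro-Michael to 9 and feed the more stable all-equatorial isomer. The fallback comes back to the route at 10.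

The coupling of step 12 may fail because zinc metal or the organozinc damages the O–O bond before coupling. The fallback inverts the polarity so that the peroxide fragment is only ever an electrophile and no zinc metal is used. It sets out from iodide 13 and enyne 20: hydrozirconation of 20 (Cp2Zr(H)Cl, THF) gives dienylzirconocene 21, which is coupled directly with 13 under phosphine-free Pd(acac)2/LiBr catalysis in THF/NMP at 55 °C (the known alkyl halide–alkenylzirconium Negishi-type coupling). It comes back to the route at ester 24.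

The hydroperoxysilylation of step 4 may suffer from competing cobalt hydride reduction or α-peroxidation of the two enoates. The fallback changes the order so that the 1,1-disubstituted alkene is the only C=C present when the peroxide is installed. It sets out from diol 5, which under the same Co(thd)2/O2/Et3SiH conditions gives (2S,6S)-2,4,6-trimethyl-4-[(triethylsilyl)peroxy]heptane-1,7-diol F1. TEMPO/PhI(OAc)2 oxidation then gives (2S,6S)-2,4,6-trimethyl-4-[(triethylsilyl)peroxy]heptanedial F2, which is treated in the same flask with Ph3P=CHCO2Me. It comes back to the route at silyl peroxide 8.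

## Further compounds

F1 | step 4 | (2S,6S)-2,4,6-trimethyl-4-[(triethylsilyl)peroxy]heptane-1,7-diol | OC[C@@H](C)CC(C)(OO[Si](CC)(CC)CC)C[C@H](C)CO
F2 | step 4 | (2S,6S)-2,4,6-trimethyl-4-[(triethylsilyl)peroxy]heptanedial | O=C[C@@H](C)CC(C)(OO[Si](CC)(CC)CC)C[C@H](C)C=O
F3 | step 5 | methyl (2E,4S)-5-[(3R,4S,6S)-3-(2-methoxy-2-oxoethyl)-4,6-dimethyl-1,2-dioxan-6-yl]-4-methylpent-2-enoate | COC(=O)/C=C/[C@@H](C)C[C@@]1(C)C[C@H](C)[C@@H](CC(=O)OC)OO1
F0 | step 12 | none | none
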